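**Plan**

1. Retrosynthesis: the ring bond C3–C4 (methyl-bearing olefinic carbon to carbinol carbon) is cut first, which opens the cyclohexenone to the acyclic (Z)-β-iodoenone aldehyde 16. Then follow C3–I/C2–H (ynone 14), C1–C2 (lactone 11 plus 1-propynyllithium) and the C5–CH2 bond to the C20 chain (alkylation with geranylgeranyl bromide 7).
2. Enabling feature: in the ring C1–C6 the C1 carbonyl and the C4 carbinol are 1,4-related across the C2=C3 olefin (a γ-hydroxy enone). C3 (enone β-carbon) and C4 (aldehyde carbon) are therefore both acceptor carbons; C3 is turned into a donor as an alkenylchromium species and closes the only ring onto C4.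
3. Forward: the chain is joined to a four-carbon succinate unit (C4–C5–C6–C1), and a temporary γ-lactone tells C4 from C1. The C1 end becomes the ynone and then the Z-iodoenone, the C4 end becomes the aldehyde, and the ring arises in the last step without protecting groups.
4. Stereochemistry: C5 comes from (S)-4-benzyl-2-oxazolidinone (Evans alkylation); C4 comes from C5 by 1,2-induction in the ring closure (4,5-cis). The three E olefins come from geranylgeraniol; the Z-iodoenone from anti hydroiodination becomes the ring olefin.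

Key step: step 8

Remark: the (4S,5S) descriptors of the target correspond to a cis arrangement of the C4 hydroxyl and the C5 side chain; all-E geranylgeraniol and solid 1-propynyllithium are taken as purchasable.

**Step 1**
Reactants: 1 (S)-4-benzyl-2-oxazolidinone; 2 4-tert-butoxy-4-oxobutanoic acid (mono-tert-butyl succinate); 3 pivaloyl chloride
Product: 5 tert-butyl 4-[(4S)-4-benzyl-2-oxo-1,3-oxazolidin-3-yl]-4-oxobutanoate, via mixed pivalic anhydride 4 (not isolated)
Conditions: 2, 3, Et3N, THF, −20 °C; then 1, LiCl, −20 → 23 °C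
Reagents that add atoms: none
Why: Mixed-anhydride N-acylation of an oxazolidinone (LiCl/Et3N variant), in which the oxazolidinone should attack the unhindered succinyl carbonyl of 4 rather than the pivaloyl carbonyl, with no new stereocentre and the tert-butyl ester untouched.

**Step 2**
Reactants: 6 (2E,6E,10E)-geranylgeraniol
Product: 7 (2E,6E,10E)-geranylgeranyl bromide
Conditions: PBr3 (0.4 equiv), Et2O, −10 °C, dark; used crude
Reagents that add atoms: phosphorus tribromide, BrP(Br)Br
Why: Bromination of a primary allylic alcohol with PBr3 at low temperature is an SN2 displacement that should keep the 2E geometry and leave the other olefins alone.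

**Step 3**
Reactants: 5 tert-butyl 4-[(4S)-4-benzyl-2-oxo-1,3-oxazolidin-3-yl]-4-oxobutanoate; 7 geranylgeranyl bromide
Product: 9 tert-butyl (3S,5E,9E,13E)-3-{[(4S)-4-benzyl-2-oxo-1,3-oxazolidin-3-yl]carbonyl}-6,10,14,18-tetramethylnonadeca-5,9,13,17-tetraenoate, via sodium Z-enolate 8 (not isolated)
Conditions: NaN(SiMe3)2 (1.1 equiv), THF, −78 °C; then 7 (1.3 equiv), −78 → −40 °C
Reagents that add atoms: none
Why: Evans asymmetric alkylation, in which the chelated Z-enolate 8 (the imide α-CH2 is far more acidic than the ester α-CH2) should be attacked by the primary allylic bromide on the face opposite the benzyl group, which sets the future C5 as S.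

**Step 4**
Reactants: 9 the alkylated imide
Product: 11 (4S)-4-[(2E,6E,10E)-3,7,11,15-tetramethylhexadeca-2,6,10,14-tetraen-1-yl]oxolan-2-one (β-geranylgeranyl-γ-butyrolactone), via hydroxy tert-butyl ester 10 (not isolated)
Conditions: LiBH4 (1.2 equiv), H2O (1.2 equiv), Et2O, 0 °C; aqueous work-up; then p-TsOH·H2O (10 mol %), CH2Cl2, 23 °C
Reagents that add atoms: none
Why: Reductive cleavage of the N-acyloxazolidinone by LiBH4 (tert-butyl ester and trisubstituted olefins inert) followed by acid-catalysed lactonization of the γ-hydroxy tert-butyl ester should give the lactone, and the stereocentre, never α to a carbonyl after the reduction, is retained.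

**Step 5**
Reactants: 11 the lactone; 12 1-propynyllithium
Product: 14 (6S,8E,12E,16E)-6-(hydroxymethyl)-9,13,17,21-tetramethyldocosa-8,12,16,20-tetraen-2-yn-4-one, via lithium lactolate 13 (not isolated)
Conditions: THF, −78 °C; then AcOH (1.5 equiv), −78 → 0 °C
Reagents that add atoms: none
Why: Mono-addition of a lithium acetylide to a γ-lactone, in which the tetrahedral lactolate 13 is stable at −78 °C and should shield the carbonyl from a second addition until protonation releases the open-chain hydroxy ynone.

**Step 6**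
Reactants: 14 the hydroxy ynone
Product: 15 (2Z,6S,8E,12E,16E)-6-(hydroxymethyl)-2-iodo-9,13,17,21-tetramethyldocosa-2,8,12,16,20-pentaen-4-one
Conditions: NaI (2 equiv), AcOH, 23 °C, dark
Reagents that add atoms: sodium iodide, [Na+].[I-]
Why: Conjugate hydroiodination of an ynone, in which iodide adds to the β-carbon and the allenolate is protonated anti to iodine under kinetic control, should give the Z-iodoenone (iodine cis to the carbonyl) while AcOH at 23 °C leaves the trisubstituted olefins alone.

**Step 7**
Reactants: 15 the Z-iodoenone alcohol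
Product: 16 (2S,5Z)-6-iodo-4-oxo-2-[(2E,6E,10E)-3,7,11,15-tetramethylhexadeca-2,6,10,14-tetraen-1-yl]hept-5-enal
Conditions: Dess–Martin periodinane (1.3 equiv), NaHCO3, CH2Cl2, 0 °C; short silica plug, used at once
Reagents that add atoms: none
Why: Buffered Dess–Martin oxidation of the primary alcohol should give the α-branched aldehyde without epimerization at C5 and without touching the iodoalkene or the olefins.

**Step 8**
Reactants: 16 the Z-iodoenone aldehyde
Product: 19 (4S,5S)-4-hydroxy-3-methyl-5-[(2E,6E,10E)-3,7,11,15-tetramethylhexadeca-2,6,10,14-tetraen-1-yl]cyclohex-2-en-1-one, via alkenylchromium dichloride 17 (not isolated), via chromium alkoxide 18 (not isolated)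
Conditions: CrCl2 (6 equiv), NiCl2 (2 mol %), degassed DMSO (0.01 M), 23 °C; then aq. NH4Cl
Reagents that add atoms: none
Why: Zerovalent nickel, formed from NiCl2 by divalent chromium, inserts into the C–I bond of 16 with retention and hands the alkenyl group to trivalent chromium, so that C3, normally the electrophilic β-carbon of the enone, becomes the nucleophile 17, which adds to the aldehyde carbon C4 through a chromium-bridged four-centre transition state and ends as alkoxide 18. The closest known reaction type is the intramolecular Nozaki–Hiyama–Kishi coupling of iodoalkenes, β-iodo enoates and enones included, with aldehydes. The six-membered ring closes in the 6-exo-trig mode at the aldehyde C=O, and only the Z geometry of C2=C3 lets C3 reach C4, this olefin becoming the endocyclic one. The new stereocentre C4 is controlled by C5 (1,2-induction): in the half-chair transition state the side chain on C5 lies pseudo-equatorial and antiperiplanar to the incoming C3 (Felkin–Anh), and the aldehyde oxygen lies pseudo-axial, anti to H-5, where it reaches chromium and avoids A(1,2) strain with the C3 methyl, which should favour the 4,5-cis (4S) alcohol. The step needs chemoselectivity for the aldehyde over the C1 ketone and for the C–I bond over the four olefins, which the aldehyde preference and low basicity of alkenylchromium reagents secure, and it needs C5 to stay intact, which the neutral medium secures.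

**Compound list**

1 | (S)-4-benzyl-2-oxazolidinone | O=C1N[C@@H](Cc2ccccc2)CO1 | starting material
2 | 4-tert-butoxy-4-oxobutanoic acid (mono-tert-butyl succinate) | CC(C)(C)OC(=O)CCC(=O)O | starting material
3 | pivaloyl chloride | CC(C)(C)C(=O)Cl | starting material
4 | mixed pivalic anhydride of 2 (4-tert-butoxy-4-oxobutanoic pivalic anhydride) | CC(C)(C)OC(=O)CCC(=O)OC(=O)C(C)(C)C | intermediate
5 | tert-butyl 4-[(4S)-4-benzyl-2-oxo-1,3-oxazolidin-3-yl]-4-oxobutanoate | CC(C)(C)OC(=O)CCC(=O)N1[C@@H](Cc2ccccc2)COC1=O | intermediate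
6 | (2E,6E,10E)-geranylgeraniol | CC(C)=CCC/C(C)=C/CC/C(C)=C/CC/C(C)=C/CO | starting material
7 | (2E,6E,10E)-geranylgeranyl bromide | CC(C)=CCC/C(C)=C/CC/C(C)=C/CC/C(C)=C/CBr | intermediate
8 | sodium Z-enolate of imide 5 | CC(C)(C)OC(=O)C/C=C(\[O-])N1[C@@H](Cc2ccccc2)COC1=O.[Na+] | intermediate
9 | tert-butyl (3S,5E,9E,13E)-3-{[(4S)-4-benzyl-2-oxo-1,3-oxazolidin-3-yl]carbonyl}-6,10,14,18-tetramethylnonadeca-5,9,13,17-tetraenoate | CC(C)=CCC/C(C)=C/CC/C(C)=C/CC/C(C)=C/C[C@H](C(=O)N1[C@@H](Cc2ccccc2)COC1=O)CC(=O)OC(C)(C)C | intermediate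
10 | tert-butyl (3S,5E,9E,13E)-3-(hydroxymethyl)-6,10,14,18-tetramethylnonadeca-5,9,13,17-tetraenoate | CC(C)=CCC/C(C)=C/CC/C(C)=C/CC/C(C)=C/C[C@H](CO)CC(=O)OC(C)(C)C | intermediate
11 | (4S)-4-[(2E,6E,10E)-3,7,11,15-tetramethylhexadeca-2,6,10,14-tetraen-1-yl]oxolan-2-one | CC(C)=CCC/C(C)=C/CC/C(C)=C/CC/C(C)=C/C[C@H]1CC(=O)OC1 | intermediate
12 | 1-propynyllithium | [Li]C#CC | starting material
13 | lithium (4S)-2-(prop-1-yn-1-yl)-4-geranylgeranyloxolan-2-olate (both epimers at C2) | CC(C)=CCC/C(C)=C/CC/C(C)=C/CC/C(C)=C/C[C@H]1CC([O-])(C#CC)OC1.[Li+] | intermediate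
14 | (6S,8E,12E,16E)-6-(hydroxymethyl)-9,13,17,21-tetramethyldocosa-8,12,16,20-tetraen-2-yn-4-one | CC(C)=CCC/C(C)=C/CC/C(C)=C/CC/C(C)=C/C[C@H](CO)CC(=O)C#CC | intermediate
15 | (2Z,6S,8E,12E,16E)-6-(hydroxymethyl)-2-iodo-9,13,17,21-tetramethyldocosa-2,8,12,16,20-pentaen-4-one | CC(C)=CCC/C(C)=C/CC/C(C)=C/CC/C(C)=C/C[C@H](CO)CC(=O)/C=C(/C)I | intermediate
16 | (2S,5Z)-6-iodo-4-oxo-2-[(2E,6E,10E)-3,7,11,15-tetramethylhexadeca-2,6,10,14-tetraen-1-yl]hept-5-enal | CC(C)=CCC/C(C)=C/CC/C(C)=C/CC/C(C)=C/C[C@H](C=O)CC(=O)/C=C(/C)I | intermediate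
17 | alkenylchromium dichloride derived from 16 (chromium in place of iodine, geometry retained) | CC(C)=CCC/C(C)=C/CC/C(C)=C/CC/C(C)=C/C[C@H](C=O)CC(=O)/C=C(/C)[Cr](Cl)Cl | intermediate
18 | dichlorochromium alkoxide of the target | CC(C)=CCC/C(C)=C/CC/C(C)=C/CC/C(C)=C/C[C@H]1CC(=O)C=C(C)[C@H]1O[Cr](Cl)Cl | intermediate
19 | (4S,5S)-4-hydroxy-3-methyl-5-[(2E,6E,10E)-3,7,11,15-tetramethylhexadeca-2,6,10,14-tetraen-1-yl]cyclohex-2-en-1-one | CC(C)=CCC/C(C)=C/CC/C(C)=C/CC/C(C)=C/C[C@H]1CC(=O)C=C(C)[C@H]1O | target

**Step count and risks**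

Total step count: 8. Longest linear sequence: 7 steps (steps 1, 3, 4, 5, 6, 7, 8 from 1 and 2); step 2 is a one-step side branch.

Three steps most likely to fail:

1. Step 8 – poor facial selectivity at the aldehyde, so that the 4,5-trans alcohol forms in a large share. Fallback (from 16, back to the route at 19): the same CrCl2/NiCl2 closure is run and the (4R,5S)-trans alcohol F1 is separated. Its C4 is then inverted by Mitsunobu esterification with 4-nitrobenzoic acid (PPh3, DIAD, THF, 0 °C) to the cis 4-nitrobenzoate F2, and brief methanolysis (K2CO3, MeOH, 0 °C) should give 19.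

2. Step 6 – ring–chain tautomerism of the free γ-hydroxy ynone to its cyclic hemiketal followed by dehydration in AcOH, or drift of the Z-iodoenone to the E isomer. Fallback (from 14, back at 15): the alcohol is first silylated (TBSCl, imidazole, DMF) to the silyl ether ynone F3. Hydroiodination (NaI, AcOH, 23 °C) then gives the silyl-protected Z-iodoenone F4, and HF·pyridine in THF/pyridine at 0 °C should release 15.

3. Step 5 – a second acetylide addition to the ynone or enolization of the lactone by the acetylide. Fallback (from 11, back at 14): the lactone is opened with Me(MeO)NH·HCl/AlMe3 (CH2Cl2, 0 °C) to the hydroxy Weinreb amide F5. Treatment with 1-propynylmagnesium bromide (3 equiv, THF, 0 °C), whose chelated adduct cannot add twice, should then give 14.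

**Further compounds**

F1 | step 8 | (4R,5S)-4-hydroxy-3-methyl-5-[(2E,6E,10E)-3,7,11,15-tetramethylhexadeca-2,6,10,14-tetraen-1-yl]cyclohex-2-en-1-one | CC(C)=CCC/C(C)=C/CC/C(C)=C/CC/C(C)=C/C[C@H]1CC(=O)C=C(C)[C@@H]1O
F2 | step 8 | (1S,6S)-2-methyl-4-oxo-6-[(2E,6E,10E)-3,7,11,15-tetramethylhexadeca-2,6,10,14-tetraen-1-yl]cyclohex-2-en-1-yl 4-nitrobenzoate | CC(C)=CCC/C(C)=C/CC/C(C)=C/CC/C(C)=C/C[C@H]1CC(=O)C=C(C)[C@H]1OC(=O)c2ccc(cc2)[N+](=O)[O-]
F3 | step 6 | (6S,8E,12E,16E)-6-{[tert-butyl(dimethyl)silyl]oxymethyl}-9,13,17,21-tetramethyldocosa-8,12,16,20-tetraen-2-yn-4-one | CC(C)=CCC/C(C)=C/CC/C(C)=C/CC/C(C)=C/C[C@H](CO[Si](C)(C)C(C)(C)C)CC(=O)C#CC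
F4 | step 6 | (2Z,6S,8E,12E,16E)-6-{[tert-butyl(dimethyl)silyl]oxymethyl}-2-iodo-9,13,17,21-tetramethyldocosa-2,8,12,16,20-pentaen-4-one | CC(C)=CCC/C(C)=C/CC/C(C)=C/CC/C(C)=C/C[C@H](CO[Si](C)(C)C(C)(C)C)CC(=O)/C=C(/C)I
F5 | step 5 | (3S,5E,9E,13E)-3-(hydroxymethyl)-N-methoxy-N,6,10,14,18-pentamethylnonadeca-5,9,13,17-tetraenamide | CC(C)=CCC/C(C)=C/CC/C(C)=C/CC/C(C)=C/C[C@H](CO)CC(=O)N(C)OC
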